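I started from the constants, and the one I could read was k, the second-order constant of Z + D at 20 °C, held in Saturday's run.

| flask | Z | D | temperature | remark | time |
|---|---|---|---|---|---|
| Friday's | 1.4 M | 0.60 equiv | −5 °C | run made earlier |  |
| Saturday's | 2 M | 0.60 equiv | 20 °C | run made earlier |  |
| alder | 2.7 M | 0.600 equiv |  | at 0 °C until 25 s, from then on at 40 °C | 2.0 min |
| oak | 2.7 M | 0.600 equiv | 20 °C |  | 2.0 min |
| elm | 2.7 M | 0.600 equiv | 0 °C |  | 2.0 min |
| cedar | 2.7 M | 0.600 equiv | 40 °C |  | 2.0 min |

- Friday's (time / min: Q / %, Z / %): 0.500: 6, 99; 1.00: 0, 101; 1.50: 1, 100; 3.00: 6, 97; 5.00: 9, 95; 6.00: 5, 94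
- Saturday's (time / s: Q / %, Z / %): 10.0: 2, 98; 20.0: 5, 97; 30.0: 5, 95; 50.0: 9, 91; 80.0: 12, 86; 90.0: 15, 83; 120: 15, 76

(scatter of a reading: 1.5 percentage points)

- the flask with the highest amount of Q, in percent of the Z charged ("all alike" if they lie within 1.5 percentage points) (alder / oak / elm / cedar / all alike)
- final Q, as a percentage of the Z charged, in alder
- final Q, as a percentage of the Z charged, in oak
- final Q, as a percentage of the Z charged, in elm
- final Q, as a percentage of the Z charged, in cedar



1. D is the limiting reagent. I assumed that Z and D go one to one, so the share of D's own charge lost is 1.67 times the share of the Z charge lost. I call this the D cost: points of D's charge lost per point of the Z charge lost.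

2. With rate k[Z][D], the D balance makes the logarithm of (share of Z left over share of D left) grow at k times the difference of the charges. Saturday's reading at 90.0 s has Z at 83 %, which puts D at 71.7 %. That gives a reading of k = 0.00204 /M/s.

3. Oak runs at that temperature. Its Z started by falling 0.198 /min of its charge. Held there, 2.0 min would take 39.6 %.

4. But the same logarithm gave 25.8 % lost in oak. By the end of oak the Z factor, the share of Z left, was 74.2 % and the D factor, the share of D left, 56.9 %, smaller because the D cost exceeds one. Together they left oak at 42.2 % of its starting rate.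

5. Saturday's last two readings put 73.2 % of the lost Z in Q, so I reckoned 18.9 % Q in oak.

6. The forecast named oak, with 11 % in alder, 20 % in oak (higher than my figure), 4.8 % in elm and 8 % in cedar, and held that “Q is probably consumed onward”.

7. The flasks gave 15.3 % in alder, 20.6 % in oak, 5.32 % in elm and 14.1 % in cedar, so oak held the most.

    Z + D ⇌ Q + G (K = 1.40, k = 0.0110 /M/s, Ea = 64.0 kJ/mol, ΔH = −28.0 kJ/mol)
    Z + G → E (k = 0.00150 /M/s, Ea = 55.0 kJ/mol)
    Q ⇌ L (K = 2.40, k = 0.0240 /s, Ea = 80.0 kJ/mol, ΔH = −2.00 kJ/mol)
    D → J (k = 0.00420 /s, Ea = 84.0 kJ/mol)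
    (constants at 40 °C)

Oak lost 26.2 % of its Z against my 25.8 %, and at that loss the D cost puts D at 56.3 %, while oak held 54 %, which is 1.9 percentage points lower. In elm, the forward rate of Z + D used D 21 times as fast as D → J did at 2.00 min. Elm read at 8.0 min still had 82 % of its Z, for which the D cost gives 69.5 % of D, and elm held 69 %.

The data were generated by integration with constants of no real substance, and the scatter is random.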